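The central benzene ring of gymconopin D (C1 phenethyl, C2 4‑hydroxybenzyl, C3 and C5 methoxy, C4 and C6 hydrogen) is assembled, not substituted. A Danheiser benzannulation joins a 2,3‑disubstituted cyclobutenone to methoxyacetylene in one thermal operation, making C2–C3 and C4–C5 and closing C5–C6. The feature exploited is the pattern of this ring: meta oxygens at C3 and C5 flanking a free C4–H, beside contiguous carbon substituents at C1 and C2. The alkyne delivers C3–OMe and C4–H, the cyclobutenone carbonyl becomes the C5 oxygen, and its alkene carbons bring both side chains. The precursor is 2‑(4‑benzyloxybenzyl)‑3‑[2‑(3‑benzyloxyphenyl)ethyl]cyclobut‑2‑enone, made from a 3‑ethoxycyclobutenone and a phenethyl Grignard reagent.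

Key step: step 7

Remark: the target has no stereocentre; the racemic centres of intermediates 10 and 16 vanish within the steps that form them, and ketene for step 2 is taken as the gas from a standard acetone‑pyrolysis generator.

Step 1
Reactants: 1 ethoxyacetylene; 2 4‑(benzyloxy)benzyl chloride
Product: 4 1‑(benzyloxy)‑4‑(3‑ethoxyprop‑2‑yn‑1‑yl)benzene, via lithium ethoxyacetylide 3 (not isolated)
Conditions: n‑BuLi, THF, −78 °C; then 2, DMPU, Bu4NI (cat.), −78 °C to rt
Reagents that add atoms: none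
Why: SN2 alkylation of a lithium alkoxyacetylide by a reactive para‑alkoxybenzylic chloride (acetylide alkylation), helped by DMPU and in situ iodide exchange; the benzyl aryl ether is inert to the acetylide.

Step 2
Reactants: 4 1‑(benzyloxy)‑4‑(3‑ethoxyprop‑2‑yn‑1‑yl)benzene
Product: 5 2‑[4‑(benzyloxy)benzyl]‑3‑ethoxycyclobut‑2‑en‑1‑one
Conditions: ketene (gas, from acetone pyrolysis), CH2Cl2, 0 °C to rt
Reagents that add atoms: ketene, C=C=O
Why: Thermal [2+2] cycloaddition of ketene to an electron‑rich 1‑alkoxyalkyne, the established entry to 2‑substituted 3‑alkoxycyclobutenones; the nucleophilic benzyl‑bearing alkyne carbon bonds to the ketene carbonyl carbon, so OEt ends at C3 and the benzyl group at C2.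

Step 3
Reactants: 6 2‑(3‑hydroxyphenyl)ethanol
Product: 7 2‑[3‑(benzyloxy)phenyl]ethanol
Conditions: BnBr, K2CO3, acetone, reflux
Reagents that add atoms: benzyl bromide, BrCc1ccccc1
Why: Williamson ether synthesis; carbonate deprotonates only the phenol, so the primary alcohol should stay free.

Step 4
Reactants: 7 2‑[3‑(benzyloxy)phenyl]ethanol
Product: 8 1‑(benzyloxy)‑3‑(2‑bromoethyl)benzene
Conditions: CBr4, PPh3, CH2Cl2, 0 °C to rt
Reagents that add atoms: carbon tetrabromide, BrC(Br)(Br)Br
Why: Appel reaction of a primary alcohol under neutral conditions that leave the benzyl aryl ether untouched.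

Step 5
Reactants: 8 1‑(benzyloxy)‑3‑(2‑bromoethyl)benzene; 5 2‑[4‑(benzyloxy)benzyl]‑3‑ethoxycyclobut‑2‑en‑1‑one
Product: 11 2‑[4‑(benzyloxy)benzyl]‑3‑{2‑[3‑(benzyloxy)phenyl]ethyl}cyclobut‑2‑en‑1‑one, via arylethylmagnesium bromide 9 (not isolated), via tertiary cyclobutenol 10 (not isolated)
Conditions: Mg, THF, rt; then 5, THF, −78 to 0 °C; then 1 M aq HCl, rt
Reagents that add atoms: water, O
Why: Grignard 1,2‑addition to the carbonyl of the vinylogous ester, then acid‑induced loss of the tertiary hydroxyl and hydrolysis of the ethoxy‑stabilised cation (Stork–Danheiser‑type carbonyl transposition, the standard route from 3‑ethoxycyclobutenones to 3‑substituted cyclobutenones) moves the carbonyl to the former C3; the carbinol centre of 10 is racemic and is lost.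

Step 6
Reactants: 12 chloroacetaldehyde dimethyl acetal
Product: 14 methoxyacetylene, via sodium methoxyacetylide 13 (not isolated)
Conditions: NaNH2 (3 equiv), liquid NH3, −33 °C; evaporate NH3; cold saturated aq NaCl, −20 °C, distil
Reagents that add atoms: none
Why: Two successive amide‑induced eliminations (methanol, then HCl) and deprotonation give the acetylide, which is protonated on aqueous quench; this is the classical preparation of alkoxyacetylenes from haloacetals.

Step 7
Reactants: 11 2‑[4‑(benzyloxy)benzyl]‑3‑{2‑[3‑(benzyloxy)phenyl]ethyl}cyclobut‑2‑en‑1‑one; 14 methoxyacetylene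
Product: 19 4‑[4‑(benzyloxy)benzyl]‑3‑{2‑[3‑(benzyloxy)phenyl]ethyl}‑5‑methoxyphenol, via vinylketene 15 (not isolated), via vinylcyclobutenone 16 (not isolated), via dienylketene 17 (not isolated), via cyclohexadienone 18 (not isolated)
Conditions: 14 (3 equiv), toluene, sealed tube, 80 °C then 110 °C
Reagents that add atoms: none
Why: Heating opens 11 by four‑electron conrotatory cleavage of its C(O)–CH2 bond to vinylketene 15, whose carbonyl carbon is attacked by the CH terminus of the ynol ether in a polar [2+2] cycloaddition to give 4‑vinylcyclobutenone 16, which reopens to dienylketene 17. The six‑membered ring then closes by thermal disrotatory six‑electron electrocyclisation of 17 (ketene carbon onto the terminal methylene, target bond C5–C6), and enolisation of cyclohexadienone 18 should deliver phenol 19. This is the Danheiser benzannulation of cyclobutenones with alkoxyacetylenes, a documented route to resorcinol monoethers. The product has no new stereocentre; the quaternary centre of 16 is racemic and is erased on ring opening. The only selectivity needed is the regiochemistry of the ketene–alkyne union, which the oxygen‑polarised alkyne secures so that its methoxy‑bearing carbon bonds to the benzyl‑bearing ketene carbon. Both phenols are masked as benzyl ethers because free hydroxyl groups would capture the ketenes.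

Step 8
Reactants: 19 4‑[4‑(benzyloxy)benzyl]‑3‑{2‑[3‑(benzyloxy)phenyl]ethyl}‑5‑methoxyphenol
Product: 20 2‑[4‑(benzyloxy)benzyl]‑1‑{2‑[3‑(benzyloxy)phenyl]ethyl}‑3,5‑dimethoxybenzene
Conditions: MeI, K2CO3, DMF, rt
Reagents that add atoms: iodomethane, CI
Why: Williamson O‑methylation of the only free phenol; nothing else in the molecule is nucleophilic under carbonate.

Step 9
Reactants: 20 2‑[4‑(benzyloxy)benzyl]‑1‑{2‑[3‑(benzyloxy)phenyl]ethyl}‑3,5‑dimethoxybenzene
Product: 21 gymconopin D
Conditions: H2 (1 atm), Pd/C (10 wt% palladium on carbon), EtOAc–MeOH, rt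
Reagents that add atoms: none
Why: Catalytic hydrogenolysis of both benzyl aryl ethers; the methyl ethers, the diarylmethane CH2 and the bibenzyl bridge are inert under these mild conditions.

Compound list
1 | ethoxyacetylene | CCOC#C | starting material
2 | 4‑(benzyloxy)benzyl chloride | ClCc1ccc(OCc2ccccc2)cc1 | starting material
3 | lithium ethoxyacetylide | [Li+].[C-]#COCC | intermediate (not isolated)
4 | 1‑(benzyloxy)‑4‑(3‑ethoxyprop‑2‑yn‑1‑yl)benzene | CCOC#CCc1ccc(OCc2ccccc2)cc1 | intermediate
5 | 2‑[4‑(benzyloxy)benzyl]‑3‑ethoxycyclobut‑2‑en‑1‑one | CCOC1=C(Cc2ccc(OCc3ccccc3)cc2)C(=O)C1 | intermediate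
6 | 2‑(3‑hydroxyphenyl)ethanol | OCCc1cccc(O)c1 | starting material
7 | 2‑[3‑(benzyloxy)phenyl]ethanol | OCCc1cccc(OCc2ccccc2)c1 | intermediate
8 | 1‑(benzyloxy)‑3‑(2‑bromoethyl)benzene | BrCCc1cccc(OCc2ccccc2)c1 | intermediate
9 | {2‑[3‑(benzyloxy)phenyl]ethyl}magnesium bromide | Br[Mg]CCc1cccc(OCc2ccccc2)c1 | intermediate (not isolated)
10 | 2‑[4‑(benzyloxy)benzyl]‑1‑{2‑[3‑(benzyloxy)phenyl]ethyl}‑3‑ethoxycyclobut‑2‑en‑1‑ol (racemic) | CCOC1=C(Cc2ccc(OCc3ccccc3)cc2)C(O)(CCc2cccc(OCc3ccccc3)c2)C1 | intermediate (not isolated)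
11 | 2‑[4‑(benzyloxy)benzyl]‑3‑{2‑[3‑(benzyloxy)phenyl]ethyl}cyclobut‑2‑en‑1‑one | O=C1CC(CCc2cccc(OCc3ccccc3)c2)=C1Cc1ccc(OCc2ccccc2)cc1 | intermediate
12 | chloroacetaldehyde dimethyl acetal | ClCC(OC)OC | starting material
13 | sodium methoxyacetylide | [Na+].[C-]#COC | intermediate (not isolated)
14 | methoxyacetylene | COC#C | intermediate
15 | 2‑[4‑(benzyloxy)benzyl]‑3‑{2‑[3‑(benzyloxy)phenyl]ethyl}buta‑1,3‑dien‑1‑one (vinylketene) | O=C=C(Cc1ccc(OCc2ccccc2)cc1)C(=C)CCc1cccc(OCc2ccccc2)c1 | intermediate (not isolated)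
16 | 4‑[4‑(benzyloxy)benzyl]‑4‑{4‑[3‑(benzyloxy)phenyl]but‑1‑en‑2‑yl}‑3‑methoxycyclobut‑2‑en‑1‑one (racemic) | COC1=CC(=O)C1(Cc1ccc(OCc2ccccc2)cc1)C(=C)CCc1cccc(OCc2ccccc2)c1 | intermediate (not isolated)
17 | (3E)‑4‑[4‑(benzyloxy)benzyl]‑5‑{2‑[3‑(benzyloxy)phenyl]ethyl}‑3‑methoxyhexa‑1,3,5‑trien‑1‑one (dienylketene) | O=C=C/C(OC)=C(\C(=C)CCc1cccc(OCc2ccccc2)c1)Cc1ccc(OCc2ccccc2)cc1 | intermediate (not isolated)
18 | 4‑[4‑(benzyloxy)benzyl]‑5‑{2‑[3‑(benzyloxy)phenyl]ethyl}‑3‑methoxycyclohexa‑2,4‑dien‑1‑one | COC1=CC(=O)CC(CCc2cccc(OCc3ccccc3)c2)=C1Cc1ccc(OCc2ccccc2)cc1 | intermediate (not isolated)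
19 | 4‑[4‑(benzyloxy)benzyl]‑3‑{2‑[3‑(benzyloxy)phenyl]ethyl}‑5‑methoxyphenol | COc1cc(O)cc(CCc2cccc(OCc3ccccc3)c2)c1Cc1ccc(OCc2ccccc2)cc1 | intermediate
20 | 2‑[4‑(benzyloxy)benzyl]‑1‑{2‑[3‑(benzyloxy)phenyl]ethyl}‑3,5‑dimethoxybenzene | COc1cc(OC)cc(CCc2cccc(OCc3ccccc3)c2)c1Cc1ccc(OCc2ccccc2)cc1 | intermediate
21 | gymconopin D, 3‑{2‑[2‑(4‑hydroxybenzyl)‑3,5‑dimethoxyphenyl]ethyl}phenol | COc1cc(CCc2cccc(O)c2)c(Cc2ccc(O)cc2)c(OC)c1 | target

Total step count: 9. Longest linear sequence: 6 steps (steps 1, 2, 5, 7, 8, 9; the arm through steps 3, 4, 5, 7, 8, 9 is equally long).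

Steps most likely to fail

Step 7. The thermal cascade may be diverted: the ketene intermediates can be captured by the phenol as it forms (O‑acylation) or dimerise, and the low‑boiling alkyne can escape or oligomerise before it is consumed. The fallback abandons ring construction and functionalises a preformed resorcinol dimethyl ether instead. It sets out from bromide 8 through its Grignard reagent 9. Kumada coupling of 9 with 1‑bromo‑3,5‑dimethoxybenzene (PdCl2(dppf) cat., THF, reflux) should give 1‑{2‑[3‑(benzyloxy)phenyl]ethyl}‑3,5‑dimethoxybenzene F1. Vilsmeier–Haack formylation (POCl3, DMF, 0 to 60 °C) should occur on the doubly activated ring, para to one methoxy group and next to the ethylene chain, through N‑[(2‑{2‑[3‑(benzyloxy)phenyl]ethyl}‑4,6‑dimethoxyphenyl)methylidene]‑N‑methylmethanaminium chloride F2. Aqueous NaOAc hydrolysis then gives 2‑{2‑[3‑(benzyloxy)phenyl]ethyl}‑4,6‑dimethoxybenzaldehyde F3; any isomer formylated between the two methoxy groups would be removed here. Addition of 4‑(benzyloxy)phenylmagnesium bromide F4 (from 1‑(benzyloxy)‑4‑bromobenzene and Mg in THF) should give [4‑(benzyloxy)phenyl](2‑{2‑[3‑(benzyloxy)phenyl]ethyl}‑4,6‑dimethoxyphenyl)methanol F5. Ionic deoxygenation of this doubly activated benzhydrol (Et3SiH, CF3CO2H, CH2Cl2, 0 °C) should deliver 20, where the route resumes with step 9.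

Step 2. Dimerisation or polymerisation of ketene may outrun the cycloaddition, and traces of acid may hydrate the ynol ether to an ester before it reacts. The fallback replaces gaseous ketene by a more electrophilic ketene made in the flask. It sets out from 4: dichloroketene (Cl3CCOCl, zinc–copper couple (Zn–Cu), Et2O–DME, rt) should add with the same regiochemistry to give 2‑[4‑(benzyloxy)benzyl]‑4,4‑dichloro‑3‑ethoxycyclobut‑2‑en‑1‑one F6. Reductive dechlorination (Zn, AcOH, TMEDA, EtOH, 0 °C to rt) should then return 5, and the route continues with step 5.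

Step 1. The basic acetylide may isomerise the doubly activated propargylic CH2 of the product to an allenyl ether, substitution on the aggregated lithium acetylide may stall, and the ynol ether may hydrate during isolation. The fallback exchanges the SN2 reaction for a neutral cross‑coupling. It sets out from 1: lithium ethoxyacetylide 3 is quenched with Bu3SnCl (THF, −78 °C to rt) to give tributyl(ethoxyethynyl)stannane F7. Stille coupling of F7 with benzylic chloride 2 (Pd(PPh3)4 cat., THF, 60 °C) should give 4, and the route continues with step 2.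

Further compounds
F1 | step 7 | 1‑{2‑[3‑(benzyloxy)phenyl]ethyl}‑3,5‑dimethoxybenzene | COc1cc(OC)cc(CCc2cccc(OCc3ccccc3)c2)c1
F2 | step 7 | N‑[(2‑{2‑[3‑(benzyloxy)phenyl]ethyl}‑4,6‑dimethoxyphenyl)methylidene]‑N‑methylmethanaminium chloride | C[N+](C)=Cc1c(OC)cc(OC)cc1CCc1cccc(OCc2ccccc2)c1.[Cl-]
F3 | step 7 | 2‑{2‑[3‑(benzyloxy)phenyl]ethyl}‑4,6‑dimethoxybenzaldehyde | COc1cc(OC)c(C=O)c(CCc2cccc(OCc3ccccc3)c2)c1
F4 | step 7 | 4‑(benzyloxy)phenylmagnesium bromide | Br[Mg]c1ccc(OCc2ccccc2)cc1
F5 | step 7 | [4‑(benzyloxy)phenyl](2‑{2‑[3‑(benzyloxy)phenyl]ethyl}‑4,6‑dimethoxyphenyl)methanol (racemic) | COc1cc(OC)c(C(O)c2ccc(OCc3ccccc3)cc2)c(CCc2cccc(OCc3ccccc3)c2)c1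
F6 | step 2 | 2‑[4‑(benzyloxy)benzyl]‑4,4‑dichloro‑3‑ethoxycyclobut‑2‑en‑1‑one | CCOC1=C(Cc2ccc(OCc3ccccc3)cc2)C(=O)C1(Cl)Cl
F7 | step 1 | tributyl(ethoxyethynyl)stannane | CCCC[Sn](CCCC)(CCCC)C#COCC
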